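**Plan**
- Retrosynthesis: the carboxyl group is taken back to a triisopropylsilyl-protected CH2OH, then the 1,2-dioxolane is cut at C3–C4 and at C5–O1.
- Enabling feature: ring atoms O1–O2–C3 are the peroxide of a methyl ketone (a peroxycarbenium ion), and C4–C5 are a 1,1-disubstituted alkene whose C5 already carries the methyl group and the 10-phenyldecyl chain, so C5 can become a tertiary cation.
- The alkene is cut at both ends of its (CH2)10 chain (aryl–CH2 and isopropenyl–CH2 bonds); the peroxyketal comes from silylated isoprenol by ozonolysis in methanol.
- Forward: the peroxyketal (three steps) and the alkene (two steps) are joined in one (3+2) annulation that closes the only ring; desilylation and oxidation then give the acid.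
- Stereochemistry: C3 and C5 are both set in the annulation by a confined chiral imidodiphosphorimidate counter-anion; no later step touches these two fully substituted centres.

Key step: step 6

Assumption: the sense of induction of the imidodiphosphorimidate (IDPi) acid cannot be predicted for this step; the route is written for whichever catalyst antipode delivers the drawn enantiomer, as a first run would show.

**Step 1**
Reactants: 1 3-methylbut-3-en-1-ol (isoprenol)
Product: 2 triisopropyl[(3-methylbut-3-en-1-yl)oxy]silane
Conditions: i-Pr3SiCl, imidazole, DMF, 0 °C → rt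
Reagents that add atoms: chlorotriisopropylsilane, CC(C)[Si](Cl)(C(C)C)C(C)C
Why: Imidazole-promoted silyl ether formation on an unhindered primary alcohol, with no stereocentre involved.

**Step 2**
Reactants: 2 triisopropyl[(3-methylbut-3-en-1-yl)oxy]silane
Product: 4 2-methoxy-4-[(triisopropylsilyl)oxy]butan-2-yl hydroperoxide (racemic), via carbonyl oxide 3 (not isolated)
Conditions: O3, MeOH/CH2Cl2, −78 °C; N2 purge, no reductive work-up
Reagents that add atoms: ozone, [O-][O+]=O; methanol, CO
Why: Criegee ozonolysis in methanol, in which the 1,1-disubstituted alkene fragments to formaldehyde and the more substituted carbonyl oxide 3, which methanol traps as the α-methoxy hydroperoxide (its racemic ketal centre is erased again in step 6).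

**Step 3**
Reactants: 4 2-methoxy-4-[(triisopropylsilyl)oxy]butan-2-yl hydroperoxide
Product: 5 triethyl{[2-methoxy-4-(triisopropylsilyloxy)butan-2-yl]peroxy}silane (racemic)
Conditions: Et3SiCl, imidazole, DMF, 0 °C
Reagents that add atoms: chlorotriethylsilane, CC[Si](Cl)(CC)CC
Why: O-Silylation of the hydroperoxide under mildly basic conditions, which leaves the acid-labile ketal and the peroxide bond intact.

**Step 4**
Reactants: 6 1,10-dibromodecane (3 equiv); 7 phenylmagnesium bromide
Product: 8 (10-bromodecyl)benzene
Conditions: Li2CuCl4 (3 mol %), THF, 0 °C → rt; surplus 6 recovered by distillation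
Reagents that add atoms: none
Why: Copper-catalysed cross-coupling of an aryl Grignard reagent with a primary alkyl bromide, with the excess of dibromide favouring mono-arylation.

**Step 5**
Reactants: 8 (10-bromodecyl)benzene; 9 isopropenylmagnesium bromide
Product: 10 2-methyl-12-phenyldodec-1-ene
Conditions: Li2CuCl4 (5 mol %), THF, −10 °C → rt
Reagents that add atoms: none
Why: Copper-catalysed cross-coupling of an alkenyl Grignard reagent with a primary alkyl bromide, which installs the 1,1-disubstituted alkene without moving the double bond.

**Step 6**
Reactants: 5 triethyl{[2-methoxy-4-(triisopropylsilyloxy)butan-2-yl]peroxy}silane (1.2 equiv); 10 2-methyl-12-phenyldodec-1-ene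
Product: 13 triisopropyl{2-[(3S,5S)-3,5-dimethyl-5-(10-phenyldecyl)-1,2-dioxolan-3-yl]ethoxy}silane, via peroxycarbenium ion 11 (not isolated), via tertiary carbocation 12 (not isolated)
Conditions: IDPi acid HN[P(=NSO2CF3)(3,3'-Ar2-BINOLate)]2, Ar = 3,5-(CF3)2C6H3 (5 mol %, the enantiomer that gives (3S,5S)-13), allylSiEt3 (5 mol %, pre-silylation of the acid), toluene, −78 °C
Reagents that add atoms: none
Why: Proposed new method: the silylated imidodiphosphorimidate removes methoxide from 5 (as Et3SiOMe) to give peroxycarbenium ion 11 paired with the confined chiral anion, the CH2 terminus of 10 adds to its carbon (C3–C4) to give tertiary carbocation 12, and the silylated peroxide oxygen then captures C5 (C5–O1) and hands Et3Si+ back to the anion, so the catalyst turns over. The closest known reaction types are the racemic SnCl4- or Me3SiOTf-promoted (3+2) annulation of triethylsilyl peroxyketals with 1,1-disubstituted alkenes and the imidodiphosphorimidate-catalysed asymmetric additions of alkenes and silyl nucleophiles to oxocarbenium ion pairs. The 1,2-dioxolane closes by cation–heteroatom recombination, the peroxide oxygen O1 attacking the planar C5 cation held five atoms away, as the second bond of a stepwise annulation. C3 is set when the alkene attacks one enantiotopic face of 11, chosen by the anion cavity, which has to tell the methyl group from the 2-(silyloxy)ethyl arm; C5 is set in the ring closure, in which the anion accompanying 12 has to hold the decyl chain on the face of the C3 methyl group. The step needs Markovnikov regioselectivity, secured by the 1,1-disubstituted alkene (tertiary versus primary cation), closure faster than proton loss from 12, favoured by the low temperature and the non-basic anion, and an inert side chain, secured by the bulky triisopropylsilyl ether whose oxygen neither binds the silylium centre nor attacks the cation.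

**Step 7**
Reactants: 13 triisopropyl{2-[(3S,5S)-3,5-dimethyl-5-(10-phenyldecyl)-1,2-dioxolan-3-yl]ethoxy}silane
Product: 14 2-[(3S,5S)-3,5-dimethyl-5-(10-phenyldecyl)-1,2-dioxolan-3-yl]ethan-1-ol
Conditions: Bu4NF, AcOH (1:1), THF, 0 °C → rt
Reagents that add atoms: none
Why: Fluoride-mediated silyl ether cleavage, tolerated because neither peroxide-bearing carbon carries a hydrogen, so base-induced Kornblum–DeLaMare fragmentation is impossible and the stereocentres are untouched.

**Step 8**
Reactants: 14 2-[(3S,5S)-3,5-dimethyl-5-(10-phenyldecyl)-1,2-dioxolan-3-yl]ethan-1-ol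
Product: 16 andavadoic acid {2-[(3R,5S)-3,5-dimethyl-5-(10-phenyldecyl)-1,2-dioxolan-3-yl]acetic acid}, via aldehyde 15 (not isolated)
Conditions: 2,2,6,6-tetramethylpiperidin-1-oxyl (TEMPO, 0.2 equiv), PhI(OAc)2 (2.5 equiv), CH2Cl2/MeCN/H2O, 0 °C → rt
Reagents that add atoms: water, O
Why: Oxoammonium-catalysed oxidation of the primary alcohol through aldehyde 15 and its hydrate to the acid under mildly acidic conditions that neither reduce the dialkyl peroxide nor promote β-elimination, while the fully substituted C3 and C5 cannot epimerise (the descriptor at C3 changes from S to R only through the priority change of the side chain).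

**Compound list**
1 | 3-methylbut-3-en-1-ol (isoprenol) | C=C(C)CCO | starting material
2 | triisopropyl[(3-methylbut-3-en-1-yl)oxy]silane | C=C(C)CCO[Si](C(C)C)(C(C)C)C(C)C | intermediate
3 | 4-[(triisopropylsilyl)oxy]butan-2-one O-oxide (carbonyl oxide, not isolated) | CC(CCO[Si](C(C)C)(C(C)C)C(C)C)=[O+][O-] | intermediate
4 | 2-methoxy-4-[(triisopropylsilyl)oxy]butan-2-yl hydroperoxide (racemic) | CC(OC)(CCO[Si](C(C)C)(C(C)C)C(C)C)OO | intermediate
5 | triethyl{[2-methoxy-4-(triisopropylsilyloxy)butan-2-yl]peroxy}silane (racemic) | CC(OC)(CCO[Si](C(C)C)(C(C)C)C(C)C)OO[Si](CC)(CC)CC | intermediate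
6 | 1,10-dibromodecane | BrCCCCCCCCCCBr | starting material
7 | phenylmagnesium bromide | Br[Mg]c1ccccc1 | starting material
8 | (10-bromodecyl)benzene | BrCCCCCCCCCCc1ccccc1 | intermediate
9 | isopropenylmagnesium bromide | C=C(C)[Mg]Br | starting material
10 | 2-methyl-12-phenyldodec-1-ene | C=C(C)CCCCCCCCCCc1ccccc1 | intermediate
11 | (triethylsilyloxy)[4-(triisopropylsilyloxy)butan-2-ylidene]oxonium (peroxycarbenium ion, paired with the catalyst anion, not isolated) | CC(CCO[Si](C(C)C)(C(C)C)C(C)C)=[O+]O[Si](CC)(CC)CC | intermediate
12 | 4-methyl-2-(10-phenyldecyl)-4-[(triethylsilyl)peroxy]-6-[(triisopropylsilyl)oxy]hexan-2-ylium (tertiary carbocation, peroxide-bearing carbon configured as C3 of 13, not isolated) | C[C+](CCCCCCCCCCc1ccccc1)C[C@](C)(CCO[Si](C(C)C)(C(C)C)C(C)C)OO[Si](CC)(CC)CC | intermediate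
13 | triisopropyl{2-[(3S,5S)-3,5-dimethyl-5-(10-phenyldecyl)-1,2-dioxolan-3-yl]ethoxy}silane | C[C@]1(CCCCCCCCCCc2ccccc2)C[C@](C)(CCO[Si](C(C)C)(C(C)C)C(C)C)OO1 | intermediate
14 | 2-[(3S,5S)-3,5-dimethyl-5-(10-phenyldecyl)-1,2-dioxolan-3-yl]ethan-1-ol | C[C@]1(CCCCCCCCCCc2ccccc2)C[C@](C)(CCO)OO1 | intermediate
15 | 2-[(3R,5S)-3,5-dimethyl-5-(10-phenyldecyl)-1,2-dioxolan-3-yl]acetaldehyde (not isolated) | C[C@]1(CCCCCCCCCCc2ccccc2)C[C@](C)(CC=O)OO1 | intermediate
16 | andavadoic acid, 2-[(3R,5S)-3,5-dimethyl-5-(10-phenyldecyl)-1,2-dioxolan-3-yl]acetic acid | C[C@]1(CCCCCCCCCCc2ccccc2)C[C@](C)(CC(=O)O)OO1 | target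

**Step count and risks**
Total step count: 8. Longest linear sequence: 6 (steps 1, 2, 3, 6, 7, 8).

Steps most likely to fail:

1. Step 6. The anion may not discriminate the two faces of the peroxycarbenium ion (methyl against a CH2 arm), the ring closure at C5 may proceed without control, or proton loss from the tertiary cation and acid-induced alkene isomerisation may outrun closure. The fallback is the known racemic annulation followed by resolution. It sets out from 5 and 10: SnCl4 in CH2Cl2 at −78 °C should give the stereoisomer mixture of the triisopropylsilyl-protected dioxolane F1. Bu4NF/AcOH in THF would then give the stereoisomer mixture of the dioxolanylethanol F2. This mixture would be separated by preparative HPLC on a cellulose tris(3,5-dimethylphenylcarbamate) phase, after removal of the unlike diastereomer pair on silica where possible. The (3S,5S) isomer is 14, where the route is rejoined; its absolute configuration would be assigned by comparing the rotation of the derived acid with that of the natural product.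

2. Step 8. The β-peroxy aldehyde may undergo ring-opening β-elimination, or the oxidation of the lipophilic substrate may stall at the aldehyde stage in the two-phase medium. The fallback separates the two oxidation events. It sets out from 14: Dess–Martin periodinane with NaHCO3 in dry CH2Cl2 would give aldehyde 15, which is isolated. NaClO2/NaH2PO4 with 2-methylbut-2-ene in t-BuOH/H2O (Pinnick oxidation) would then give 16, where the route is rejoined. No compound outside the list arises (entry F0).

3. Step 4. Arylation at both bromides and Grignard homocoupling in the statistical mono-coupling may leave a mixture from which the monobromide is hard to separate. The fallback uses a chain whose two ends are already different. It sets out from 7: 10-bromodecan-1-ol would be treated with 2.2 equiv of 7 (the first equivalent deprotonates the hydroxyl group) and Li2CuCl4 in THF to give 10-phenyldecan-1-ol F3. Appel bromination (CBr4, PPh3, CH2Cl2) would then return to 8.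

**Further compounds**
F1 | step 6 | triisopropyl{2-[3,5-dimethyl-5-(10-phenyldecyl)-1,2-dioxolan-3-yl]ethoxy}silane, stereocentres undefined (mixture of the four stereoisomers) | CC1(CCCCCCCCCCc2ccccc2)CC(C)(CCO[Si](C(C)C)(C(C)C)C(C)C)OO1
F2 | step 6 | 2-[3,5-dimethyl-5-(10-phenyldecyl)-1,2-dioxolan-3-yl]ethan-1-ol, stereocentres undefined (mixture of the four stereoisomers) | CC1(CCCCCCCCCCc2ccccc2)CC(C)(CCO)OO1
F0 | step 8 | none | none
F3 | step 4 | 10-phenyldecan-1-ol | OCCCCCCCCCCc1ccccc1
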